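**Strategy.** The target is traced back to an arene. In the cyclohexene ring (C1 = carbinol carbon carrying C7H2OBz, C2=C3 the alkene, C4 the benzoyloxy carbon, C5 and C6 the secondary carbinols), the cis C4,C5 diol beside the C2=C3 double bond is a benzene cis-dihydrodiol. With a halogen on C3 its absolute sense is the one toluene dioxygenase delivers. One whole-cell oxidation of bromobenzene, taken straight from the bottle, therefore forms the C4–O and C5–O bonds with both stereocentres and leaves a diene whose unhalogenated C1=C6 bond can be oxidised later. The acetonide of that diol then steers oxygenation at C6 and C1 and the attachment of C7.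

Key step: step 1

Remark: in step 1 the two electrons come from cellular NADH, which the cells regenerate from the glucose feed; reagents that only deliver protecting groups or oxygen are given by name and SMILES in the steps and carry no compound number.

Face convention: ring drawn with C1→C6 clockwise, β towards the viewer. The target has C4–OBz β, C5–OH β, C6–OH α, C1–OH α, C1–CH2OBz β.

Step 1
Reactants: 1 bromobenzene
Product: 2 (1S,2S)-3-bromocyclohexa-3,5-diene-1,2-diol
Conditions: E. coli JM109(pDTG601) whole cells (toluene dioxygenase, IPTG-induced), glucose feed, air, pH 7, 30 °C; EtOAc extraction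
Reagents that add atoms: dioxygen, O=O
Why: The Rieske non-heme iron oxygenase, supplied with two electrons from NADH through its reductase and ferredoxin, activates O2 at the mononuclear iron and transfers both oxygen atoms to one face of the C2–C3 bond of bromobenzene (target C4 and C5); because the recombinant strain lacks the cis-diol dehydrogenase, the reaction stops at the cyclohexadiene cis-diol instead of the catechol. The closest known reaction type is this very one, toluene dioxygenase cis-dihydroxylation of monohalobenzenes. No ring is closed. Both new stereocentres (diol C1 and C2, target C5 and C4) are fixed by the active site, which binds the halogen where the methyl group of toluene normally sits and so exposes a single face of the adjacent bond, giving the (1S,2S) diol. The step needs 2,3- over 3,4-regioselectivity and one enantiotopic face, and both are secured by the lone bromine substituent acting as the recognition element; the same bromine later keeps its own double bond out of the osmylation.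

Step 2
Reactants: 2 (1S,2S)-3-bromocyclohexa-3,5-diene-1,2-diol
Product: 3 (3aS,7aS)-4-bromo-2,2-dimethyl-3a,7a-dihydro-1,3-benzodioxole
Conditions: 2,2-dimethoxypropane, p-TsOH·H2O (cat.), acetone, rt; used at once
Reagents that add atoms: 2,2-dimethoxypropane, COC(C)(C)OC
Why: Acid-catalysed transacetalisation (acetonide formation) is fast for a cis-1,2-diol, protects the acid-labile diene diol against dehydration to bromophenol and places a cis-fused dioxolane on the β face, with no stereocentre created.

Step 3
Reactants: 3 (3aS,7aS)-4-bromo-2,2-dimethyl-3a,7a-dihydro-1,3-benzodioxole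
Product: 4 (3aS,4R,5R,7aS)-7-bromo-2,2-dimethyl-3a,4,5,7a-tetrahydro-1,3-benzodioxole-4,5-diol
Conditions: OsO4 (2 mol %), NMO, acetone/H2O, rt
Reagents that add atoms: osmium tetroxide, O=[Os](=O)(=O)=O; N-methylmorpholine N-oxide, C[N+]1([O-])CCOCC1; water, O
Why: Upjohn catalytic syn-dihydroxylation takes the electron-richer unhalogenated C1=C6 bond and attacks the face opposite the cis-fused acetonide, so both new hydroxyls are α and C6–OH is set trans to C5–O.

Step 4
Reactants: 4 (3aS,4R,5R,7aS)-7-bromo-2,2-dimethyl-3a,4,5,7a-tetrahydro-1,3-benzodioxole-4,5-diol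
Product: 5 (3aS,4R,5R,7aR)-2,2-dimethyl-3a,4,5,7a-tetrahydro-1,3-benzodioxole-4,5-diol
Conditions: Bu3SnH, AIBN (cat.), THF, reflux; KF work-up
Reagents that add atoms: none
Why: Radical-chain hydrodebromination of the vinyl bromide with tin hydride removes the placeholder once its regiochemical task is done, so that the later enone is not a vinylogous acyl bromide, while hydroxyls, acetonide and all stereocentres are untouched.

Step 5
Reactants: 5 (3aS,4R,5R,7aR)-2,2-dimethyl-3a,4,5,7a-tetrahydro-1,3-benzodioxole-4,5-diol
Product: 6 (3aS,4S,7aR)-4-hydroxy-2,2-dimethyl-3a,7a-dihydro-1,3-benzodioxol-5(4H)-one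
Conditions: 4-acetamido-TEMPO (2.2 equiv), p-TsOH·H2O (2.2 equiv), CH2Cl2, 0 °C
Reagents that add atoms: none
Why: Oxoammonium oxidation by the bulky salt formed through acid-promoted disproportionation of the nitroxide abstracts hydride fastest from the allylic and less crowded C1 carbinol, and the resulting α-ketol hydroxyl at C6 is deactivated towards a second oxidation, so only the C1 ketone forms.

Step 6
Reactants: 6 (3aS,4S,7aR)-4-hydroxy-2,2-dimethyl-3a,7a-dihydro-1,3-benzodioxol-5(4H)-one; 7 dibromomethane
Product: 8 (3aS,4R,7aR)-2,2-dimethyl-5-methylidene-3a,4,5,7a-tetrahydro-1,3-benzodioxol-4-ol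
Conditions: Zn, CH2Br2, TiCl4 (reagent pre-formed in THF, 4 equiv), CH2Cl2, 0 °C to rt; NaHCO3 quench
Reagents that add atoms: dibromomethane, BrCBr
Why: Takai–Lombardo methylenation uses a non-basic gem-dimetallic CH2 donor that adds 1,2 to the enone carbonyl and tolerates the free hydroxyl at the cost of one equivalent, so neither epimerisation at C6 nor enolate-driven loss of the C5 oxygen with aromatisation can set in.

Step 7
Reactants: 8 (3aS,4R,7aR)-2,2-dimethyl-5-methylidene-3a,4,5,7a-tetrahydro-1,3-benzodioxol-4-ol
Product: 9 (3aS,4S,5S,7aR)-2,2-dimethyl-3a,7a-dihydro-4H-spiro[1,3-benzodioxole-5,2'-oxiran]-4-ol (C1–C7 spiro-epoxide, epoxide oxygen α, cis to C6–OH)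
Conditions: VO(acac)2 (5 mol %), t-BuOOH (1.3 equiv, decane), CH2Cl2, 0 °C to rt
Reagents that add atoms: tert-butyl hydroperoxide, CC(C)(C)OO
Why: Vanadium-catalysed hydroxyl-directed epoxidation (Sharpless VO(acac)2/TBHP) delivers oxygen from the vanadate ester of the α-oriented C6 hydroxyl to the α face of the allylic exocyclic C1=C7 bond only, the ring alkene being merely homoallylic and deactivated by the C4 oxygen, which sets C1 with its C–O bond cis to C6–OH.

Step 8
Reactants: 9 (3aS,4S,5S,7aR)-2,2-dimethyl-3a,7a-dihydro-4H-spiro[1,3-benzodioxole-5,2'-oxiran]-4-ol; 10 benzoic acid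
Product: 11 [(3aS,4S,5S,7aR)-4,5-dihydroxy-2,2-dimethyl-3a,4,5,7a-tetrahydro-1,3-benzodioxol-5-yl]methyl benzoate
Conditions: PhCO2H (1.5 equiv), CsOBz (0.3 equiv), DMF, 70 °C
Reagents that add atoms: benzoic acid, OC(=O)c1ccccc1
Why: Carboxylate SN2 opening of a 2,2-disubstituted epoxide occurs at the unhindered methylene C7 because the fully substituted C1 cannot be attacked with inversion, so the C1–O bond and configuration are retained, the benzoate lands on C7 and the acid buffer protonates the tertiary alkoxide before acyl transfer.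

Step 9
Reactants: 11 [(3aS,4S,5S,7aR)-4,5-dihydroxy-2,2-dimethyl-3a,4,5,7a-tetrahydro-1,3-benzodioxol-5-yl]methyl benzoate
Product: 12 [(3aR,4S,5S,7aR)-4-{[tert-butyl(dimethyl)silyl]oxy}-5-hydroxy-2,2-dimethyl-3a,4,5,7a-tetrahydro-1,3-benzodioxol-5-yl]methyl benzoate
Conditions: TBSOTf (1.3 equiv), 2,6-lutidine, CH2Cl2, −78 to −20 °C
Reagents that add atoms: tert-butyldimethylsilyl trifluoromethanesulfonate, CC(C)(C)[Si](C)(C)OS(=O)(=O)C(F)(F)F
Why: Silyl ether formation with the silyl triflate caps the only secondary hydroxyl, C6–OH, while the neighbouring tertiary C1–OH is too hindered to react at low temperature, which blocks C6 and screens C5 for the later acylation.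

Step 10
Reactants: 12 [(3aR,4S,5S,7aR)-4-{[tert-butyl(dimethyl)silyl]oxy}-5-hydroxy-2,2-dimethyl-3a,4,5,7a-tetrahydro-1,3-benzodioxol-5-yl]methyl benzoate
Product: 13 [(1S,4R,5R,6S)-6-{[tert-butyl(dimethyl)silyl]oxy}-1,4,5-trihydroxycyclohex-2-en-1-yl]methyl benzoate
Conditions: AcOH/H2O (4:1), 50 °C
Reagents that add atoms: none
Why: Mild aqueous acid hydrolysis of the isopropylidene acetal of a cis-diol with one allylic oxygen is faster than cleavage of a hindered secondary TBS ether or of a benzoate, which frees C4–OH and C5–OH without touching a stereocentre.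

Step 11
Reactants: 13 [(1S,4R,5R,6S)-6-{[tert-butyl(dimethyl)silyl]oxy}-1,4,5-trihydroxycyclohex-2-en-1-yl]methyl benzoate; 14 benzoyl chloride
Product: 15 [(1S,4R,5R,6S)-4-(benzoyloxy)-6-{[tert-butyl(dimethyl)silyl]oxy}-1,5-dihydroxycyclohex-2-en-1-yl]methyl benzoate
Conditions: BzCl (1.1 equiv), pyridine, CH2Cl2, −40 to 0 °C
Reagents that add atoms: benzoyl chloride, O=C(Cl)c1ccccc1
Why: Acylation of an alcohol with one equivalent of acid chloride in pyridine at low temperature selects the allylic C4–OH, which has a single substituted neighbour, over C5–OH wedged between C4 and the silyloxy-bearing C6 and over the tertiary C1–OH.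

Step 12
Reactants: 15 [(1S,4R,5R,6S)-4-(benzoyloxy)-6-{[tert-butyl(dimethyl)silyl]oxy}-1,5-dihydroxycyclohex-2-en-1-yl]methyl benzoate
Product: 16 [(1S,4R,5S,6S)-4-(benzoyloxy)-1,5,6-trihydroxycyclohex-2-en-1-yl]methyl benzoate (CNP0217467.1)
Conditions: HF·pyridine, pyridine, THF, 0 °C to rt
Reagents that add atoms: none
Why: Fluoride-mediated desilylation under buffered acidic conditions excludes base-induced benzoyl migration between the cis C4 and C5 oxygens and leaves both esters, the alkene and the tertiary allylic alcohol intact, so the target is released.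

**Compound list**

1 | bromobenzene | Brc1ccccc1 | starting material
2 | (1S,2S)-3-bromocyclohexa-3,5-diene-1,2-diol | BrC1=CC=C[C@H](O)[C@@H]1O | intermediate
3 | (3aS,7aS)-4-bromo-2,2-dimethyl-3a,7a-dihydro-1,3-benzodioxole | C1=C(Br)[C@H]2OC(C)(C)O[C@H]2C=C1 | intermediate
4 | (3aS,4R,5R,7aS)-7-bromo-2,2-dimethyl-3a,4,5,7a-tetrahydro-1,3-benzodioxole-4,5-diol | O[C@@H]1C=C(Br)[C@H]2OC(C)(C)O[C@H]2[C@@H]1O | intermediate
5 | (3aS,4R,5R,7aR)-2,2-dimethyl-3a,4,5,7a-tetrahydro-1,3-benzodioxole-4,5-diol | O[C@@H]1C=C[C@H]2OC(C)(C)O[C@H]2[C@@H]1O | intermediate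
6 | (3aS,4S,7aR)-4-hydroxy-2,2-dimethyl-3a,7a-dihydro-1,3-benzodioxol-5(4H)-one | O=C1C=C[C@H]2OC(C)(C)O[C@H]2[C@@H]1O | intermediate
7 | dibromomethane | BrCBr | starting material
8 | (3aS,4R,7aR)-2,2-dimethyl-5-methylidene-3a,4,5,7a-tetrahydro-1,3-benzodioxol-4-ol | C=C1C=C[C@H]2OC(C)(C)O[C@H]2[C@@H]1O | intermediate
9 | (3aS,4S,5S,7aR)-2,2-dimethyl-3a,7a-dihydro-4H-spiro[1,3-benzodioxole-5,2'-oxiran]-4-ol | C1O[C@@]12C=C[C@H]3OC(C)(C)O[C@H]3[C@@H]2O | intermediate
10 | benzoic acid | OC(=O)c1ccccc1 | starting material
11 | [(3aS,4S,5S,7aR)-4,5-dihydroxy-2,2-dimethyl-3a,4,5,7a-tetrahydro-1,3-benzodioxol-5-yl]methyl benzoate | O=C(OC[C@@]1(O)C=C[C@H]2OC(C)(C)O[C@H]2[C@@H]1O)c1ccccc1 | intermediate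
12 | [(3aR,4S,5S,7aR)-4-{[tert-butyl(dimethyl)silyl]oxy}-5-hydroxy-2,2-dimethyl-3a,4,5,7a-tetrahydro-1,3-benzodioxol-5-yl]methyl benzoate | O=C(OC[C@@]1(O)C=C[C@H]2OC(C)(C)O[C@H]2[C@@H]1O[Si](C)(C)C(C)(C)C)c1ccccc1 | intermediate
13 | [(1S,4R,5R,6S)-6-{[tert-butyl(dimethyl)silyl]oxy}-1,4,5-trihydroxycyclohex-2-en-1-yl]methyl benzoate | O=C(OC[C@@]1(O)C=C[C@@H](O)[C@@H](O)[C@@H]1O[Si](C)(C)C(C)(C)C)c1ccccc1 | intermediate
14 | benzoyl chloride | O=C(Cl)c1ccccc1 | starting material
15 | [(1S,4R,5R,6S)-4-(benzoyloxy)-6-{[tert-butyl(dimethyl)silyl]oxy}-1,5-dihydroxycyclohex-2-en-1-yl]methyl benzoate | O=C(OC[C@@]1(O)C=C[C@@H](OC(=O)c2ccccc2)[C@@H](O)[C@@H]1O[Si](C)(C)C(C)(C)C)c1ccccc1 | intermediate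
16 | [(1S,4R,5S,6S)-4-(benzoyloxy)-1,5,6-trihydroxycyclohex-2-en-1-yl]methyl benzoate | O=C(OC[C@@]1(O)C=C[C@@H](OC(=O)c2ccccc2)[C@@H](O)[C@@H]1O)c1ccccc1 | target

Total step count: 12. Longest linear sequence: 12 steps, from bromobenzene 1 to 16.

**Steps most likely to fail**

Step 6. The free hydroxyl may consume the reagent, and Lewis-acid- or zinc-induced side reactions (acetal loss, reduction of the α-ketol, enolisation followed by loss of the C5 oxygen and aromatisation) may outrun methylene transfer. The fallback sets out from 6 and replaces one-step methylenation by addition–elimination. (Trimethylsilyl)methyllithium pre-mixed with anhydrous CeCl3 in THF at −78 °C, a nucleophilic but scarcely basic organocerium, should add 1,2 to the carbonyl to give the tertiary β-hydroxysilane (3aS,4S,7aR)-2,2-dimethyl-5-[(trimethylsilyl)methyl]-3a,4,5,7a-tetrahydro-1,3-benzodioxole-4,5-diol F1, either C5 epimer being usable. Peterson elimination with KH in THF at 0 °C to rt should then expel the silanolate and form the exocyclic alkene, so the fallback comes back to the route at 8.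

Step 8. Slow SN2 attack at the methylene next to a fully substituted carbon may allow acid-assisted ionisation of the tertiary allylic epoxide carbon (SN1 or SN2′ opening) or benzoyl transfer to the C6 oxygen to compete. The fallback sets out from 9 and separates ring opening from acylation. Aqueous KOH in DMSO at 60 °C, with no acid present, should open the epoxide at C7 to the triol (3aS,4S,5S,7aR)-5-(hydroxymethyl)-2,2-dimethyl-3a,4,5,7a-tetrahydro-1,3-benzodioxole-4,5-diol F2. Benzoyl chloride (1.05 equiv) with 2,4,6-collidine in CH2Cl2 at −40 °C should then acylate only the primary hydroxyl, and the fallback comes back to the route at 11.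

Step 11. Discrimination between the cis C4 and C5 hydroxyls may be incomplete, or the benzoyl group may migrate between them under the basic conditions. The fallback sets out from 13 and replaces kinetic site selection by stereoelectronically controlled orthoester opening. Trimethyl orthobenzoate with catalytic CSA in CH2Cl2 at rt should convert the cis C4,C5 diol into the cyclic orthobenzoate [(3aR,4S,5S,7aR)-4-{[tert-butyl(dimethyl)silyl]oxy}-5-hydroxy-2-methoxy-2-phenyl-3a,4,5,7a-tetrahydro-1,3-benzodioxol-5-yl]methyl benzoate F3, a mixture of epimers at the orthoester carbon. Brief hydrolysis in 80% aqueous acetic acid at 0 °C passes through the dioxolanylium ion and the ortho acid, which should collapse to the ester on the pseudo-axial allylic C4 oxygen and leave the equatorial C5 hydroxyl free. This assumes the half-chair with C5–O and C6–OTBS equatorial. The fallback comes back to the route at 15.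

Further compounds
F1 | step 6 | (3aS,4S,7aR)-2,2-dimethyl-5-[(trimethylsilyl)methyl]-3a,4,5,7a-tetrahydro-1,3-benzodioxole-4,5-diol (C5 epimers) | C[Si](C)(C)CC1(O)C=C[C@H]2OC(C)(C)O[C@H]2[C@@H]1O
F2 | step 8 | (3aS,4S,5S,7aR)-5-(hydroxymethyl)-2,2-dimethyl-3a,4,5,7a-tetrahydro-1,3-benzodioxole-4,5-diol | OC[C@@]1(O)C=C[C@H]2OC(C)(C)O[C@H]2[C@@H]1O
F3 | step 11 | [(3aR,4S,5S,7aR)-4-{[tert-butyl(dimethyl)silyl]oxy}-5-hydroxy-2-methoxy-2-phenyl-3a,4,5,7a-tetrahydro-1,3-benzodioxol-5-yl]methyl benzoate (orthoester epimers) | O=C(OC[C@@]1(O)C=C[C@H]2OC(OC)(c3ccccc3)O[C@H]2[C@@H]1O[Si](C)(C)C(C)(C)C)c1ccccc1
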